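The readings stem from a simulated flask with made-up constants; noise was put on by code.

I took the easy step first and averaged the last 4 chain readings of zeta. That gave the ceiling, the level at which monomer in chains stands still in that flask: 10.4%.

You asked for a quick number, so here is what that ceiling rests on in zeta. From 40.0 min to 90.0 min its free monomer fell from 8.4% to 3.4%, while monomer in chains read 10.6% and then 11.1%, against a scatter of 0.5 percentage points.

| flask | free monomer | initiator | temperature | remark | time |
|---|---|---|---|---|---|
| zeta | 1.5 M | 7.5 mM | 60 °C | the very flask that is asked about, followed so far |  |
| beta | 1.5 M | 3.8 mM | 60 °C | run made earlier |  |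
| flask | 1.5 M | 7.5 mM | 60 °C |  | 2.0 h |

- zeta (time / min: monomer in chains / %, free monomer / %): 15.0: 8.9, 18.4; 30.0: 10.1, 9.7; 40.0: 10.6, 8.4; 60.0: 10.2, 5.8; 80.0: 9.9, 4.3; 90.0: 11.1, 3.4
- beta (time / min: monomer in chains / %, free monomer / %): 1.00: 2.3, 81.4; 1.33: 2.7, 76.4; 2.00: 3.4, 68.0; 3.00: 4.8, 57.9; 5.00: 4.4, 45.1; 8.00: 5.8, 33.1; 12.0: 6.4, 25.1

(readings scatter by 0.5 percentage points)

- additions bring no volume worth counting
- the earlier runs do not show what temperature does; that part of a forecast is a guess
- a reading or a percentage of monomer in chains counts all its forms, free or not

- south: change nothing and wait 4.0 h more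
- south-east: at 2.0 h raise the temperature by 10 K, then wait 4.0 h
- west: at 2.0 h add free monomer, 50.0% of the amount charged, then wait 4.0 h

To carry the ceiling to another initiator charge, I compared zeta at 15.0 min with beta at 12.0 min, nearby times. The chain readings stood in the ratio 1.39, and the square root of the initiator charges in the ratio 1.40. So I took as my rule that, at this free monomer charge and temperature, the ceiling goes with the square root of the initiator charge, a rule read from readings with their scatter.

For this flask, which is zeta followed on, I committed to the ceiling itself at 2.0 h. I expected no gain from south. I expected none from west either, since zeta's chains stood still with free monomer present. The runs show nothing of temperature, so for south-east I put down the ceiling as a guess.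

- monomer in chains, in percent of the free monomer first charged, at 2.0 h
- the option that brings most further monomer in chains ("none" if no option brings more than 2 percentage points) (south / south-east / west / none)
- monomer in chains present, in percent of the free monomer first charged, after south-east
- monomer in chains present, in percent of the free monomer first charged, after west

The forecast read 10.5% now, none as best, 10.7% after south-east and 11.3% after west, on the view that “the initiating activity dies within minutes”.

The flask gave 10.4% at 2.0 h, and the best option was south-east: heating added 5.5 points, reaching 15.9%, while waiting added 0 points and west added 0.021 points, reaching 10.4%. In this flask initiator stood at 30.1% of its charge at 12.0 min and 0.248% at 60.0 min, while monomer in chains went from 8.59% to 10.3% and homo dimer from 58.2% to 69.8%. At 2.0 h this flask had 0% of its initiator left against 3.2% of its free monomer. Beside monomer in chains stood 14.5% isomer of the product, a pair with a relaxation half-life of 1.16 min, shorter than 2.0 h, so read both on heating.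

    initiator → 2 initiating radical (k = 0.100 /min, Ea = 109 kJ/mol)
    free monomer + initiating radical → growing radical + monomer in chains (k = 16000 /M/s, Ea = 40.0 kJ/mol)
    free monomer + growing radical → monomer in chains + growing radical, rate k3*[growing radical]*[free monomer] (k = 65000 /M/min, Ea = 46.0 kJ/mol)
    2 growing radical → dead chain (k = 3.00 × 10⁷ /M/s, Ea = 9.00 kJ/mol)
    monomer in chains ⇌ isomer of the product (K = 1.40, k = 0.350 /min, Ea = 90.0 kJ/mol, ΔH = −86.0 kJ/mol)
    2 free monomer → homo dimer (k = 0.0670 /M/min, Ea = 87.0 kJ/mol)
    crystals ⇌ monomer in chains, rate k7*(cs7 - [monomer in chains]) while solid is left; crystals form when [monomer in chains] > cs7 (solubility = 0.970 M, k = 1.10 /min)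
    (constants at 60 °C)

With 0.0019 M of initiator, the same flask has a ceiling of 5.26% by my rule. The simulation gave 5.54%.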